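**Retrosynthetic overview**
1. The C11–C12 bond is cut first: a C11 allylic phenyl sulfone of the bromodecalin opens (S)-2-methyl-2-vinyloxirane, which brings C12–C16 and the C13 carbinol, and the sulfonyl group is then removed.
2. The equatorial C3 bromide comes by inversion from an axial alcohol, and this from the C3 ketone; C5–H comes from hydrogenation of a C5=C6 alkene on the face away from the C10 methyl group.
3. The strategy rests on ring B: its tetrasubstituted C8=C9 alkene holds the C17 methyl on C8 and C11 on C9, directly beside quaternary C10, which is the imprint of an alkyne dienophile. Ring B is therefore closed by [4+2] addition of methyl but-2-ynoate to a ring-A vinylcyclohexene (diene C10=C5–C6=C7; new bonds C7–C8 and C9–C10).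
4. Ring A is (R)-carvone: carbonyl carbon = C5, methyl-bearing carbon = C10, α′-carbon = C4 (gem-dimethylated), isopropenyl-bearing carbon = C3 (isopropenyl degraded to oxygen with retention). This C3 oxygen relays the carvone chirality to C10 in the cycloaddition.
5. Ring order: ring A from the chiral pool, then ring B by the Diels–Alder reaction; the side chain is attached last.

Key step: step 7

Remark: labdane numbering is used for the atoms (C3 bears Br, C4 the gem-dimethyl group, C10 the angular methyl, C11–C16 the side chain); the C3 oxygen stereocentre taken from carvone only steers C10 and is reset at the ketone stage.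

**Step 1**
Reactants: 1 (R)-(−)-carvone
Product: 3 (5S)-2,6,6-trimethyl-5-(prop-1-en-2-yl)cyclohex-2-en-1-one (6,6-dimethylcarvone), via 6-methylcarvone 2 (not isolated)
Conditions: LiN(iPr)2, THF, −78 °C, then MeI, −78 to 0 °C; second cycle in the same flask: LiN(iPr)2, −78 °C, then MeI, DMPU, −78 °C to rt
Reagents that add atoms: iodomethane CI
Why: Kinetic α′-deprotonation of the cross-conjugated enone and SN2 methylation of the enolate, run twice (enolate alkylation), should build the C4 gem-dimethyl group, and the carvone stereocentre is not enolisable and stays as it is.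

**Step 2**
Reactants: 3 6,6-dimethylcarvone
Product: 5 (1R)-2,2,4-trimethyl-3-oxocyclohex-4-en-1-yl acetate, via methoxy hydroperoxide 4 (not isolated)
Conditions: O3, CH2Cl2/MeOH, −78 °C (to the end point of the isopropenyl alkene), N2 purge; then Ac2O, Et3N, DMAP (cat.), 0 °C to rt
Reagents that add atoms: ozone O=[O+][O-]; methanol CO
Why: Ozone should cleave the electron-rich isopropenyl alkene in preference to the enone, methanol traps the carbonyl oxide as the α-methoxy hydroperoxide, and acetylation triggers a Criegee rearrangement in which the ring carbon migrates to oxygen with retention (the methoxy oxygen ends as the acetate carbonyl oxygen), so the (R)-acetate results, and it cannot eliminate because the carbon between it and the ketone is quaternary.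

**Step 3**
Reactants: 5 acetate
Product: 6 (5R)-5-hydroxy-2,6,6-trimethylcyclohex-2-en-1-one
Conditions: K2CO3 (cat.), MeOH, 0 °C to rt
Reagents that add atoms: none
Why: Base-catalysed transesterification should remove the acetyl group without touching the stereocentre, since elimination is blocked by the quaternary α-carbon.

**Step 4**
Reactants: 6 hydroxy enone
Product: 7 (5R)-5-(tert-butyldimethylsilyloxy)-2,6,6-trimethylcyclohex-2-en-1-one
Conditions: TBSCl, imidazole, DMAP (cat.), DMF, 40 °C
Reagents that add atoms: tert-butyldimethylsilyl chloride CC(C)(C)[Si](C)(C)Cl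
Why: Imidazole-mediated silylation of the secondary alcohol should give an ether that survives hydride, organometallic and Lewis-acid steps.

**Step 5**
Reactants: 7 silyloxy enone
Product: 9 (5R)-5-(tert-butyldimethylsilyloxy)-2,6,6-trimethylcyclohex-1-en-1-yl trifluoromethanesulfonate, via lithium enolate 8 (not isolated)
Conditions: LiBH(s-Bu)3 (L-Selectride), THF, −78 °C; then PhNTf2, −78 °C to rt
Reagents that add atoms: N-phenylbis(trifluoromethanesulfonimide) O=S(=O)(N(c1ccccc1)S(=O)(=O)C(F)(F)F)C(F)(F)F
Why: The bulky hydride should add 1,4 to the β-unsubstituted enone, whose carbonyl is flanked by a quaternary carbon, and the regiodefined enolate is O-triflated (conjugate reduction with enolate trapping), which fixes the tetrasubstituted C5=C10 alkene.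

**Step 6**
Reactants: 9 enol triflate; 10 tributyl(vinyl)stannane
Product: 11 (4R)-4-(tert-butyldimethylsilyloxy)-1,3,3-trimethyl-2-vinylcyclohex-1-ene
Conditions: Pd2(dba)3 (cat.), AsPh3, LiCl, NMP, 60 °C
Reagents that add atoms: none
Why: Stille coupling of hindered 2,6,6-trimethylcyclohexenyl triflates with vinylstannanes is established under zerovalent palladium with a weakly bound arsine ligand, and it should install the C6=C7 vinyl group.

**Step 7**
Reactants: 11 diene; 12 methyl but-2-ynoate
Product: 13 methyl (6R,8aR)-6-(tert-butyldimethylsilyloxy)-2,5,5,8a-tetramethyl-3,5,6,7,8,8a-hexahydronaphthalene-1-carboxylate (C5=C6 and C8=C9 alkenes; C10 methyl cis to the C3 oxygen)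
Conditions: EtAlCl2 (1.5 equiv), 12 (3 equiv), CH2Cl2, −20 °C to rt; dilute HCl work-up
Reagents that add atoms: none
Why: Complexation of the ester by EtAlCl2 lowers the ynoate LUMO, and a concerted but strongly asynchronous [4+2] cycloaddition should follow in which the open terminus C7 of the s-cis diene bonds first to the β-carbon of the ynoate (which becomes C8 with its methyl) and the fully substituted terminus C10 then closes onto the ester-bearing carbon (which becomes C9, so the ester carbon is C11). The closest known reactions are the Diels–Alder additions of 2,6,6-trimethyl-1-vinylcyclohexene to acetylenic esters used for drimane skeletons, and Lewis-acid-accelerated ynoate cycloadditions. Ring B is closed by this intermolecular cycloaddition, both sigma bonds (C7–C8 and C9–C10) forming in one event, as a 1,4-cyclohexadiene that cannot aromatise because C10 is quaternary. The one new stereocentre, C10, is controlled by the C3 silyloxy stereocentre: in the ring-A half-chair with the silyloxy group equatorial, the pseudo-axial C4 methyl and the axial C2 hydrogen shield the face that carries the silyloxy group, so the dienophile should add to the other face and the C10 methyl becomes axial and cis to the C3 oxygen (10R). The step needs regioselectivity, which comes from the alkyl groups at C10 and C5 placing the largest HOMO coefficient at C7 opposite the electrophilic β-carbon of the complexed ynoate, and π-facial selectivity, which comes from the C3/C4 substitution just described. EtAlCl2 also scavenges protons, which protects the acid-sensitive diene and the silyl ether.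

**Step 8**
Reactants: 13 Diels–Alder adduct
Product: 14 methyl (4aS,6R,8aR)-6-(tert-butyldimethylsilyloxy)-2,5,5,8a-tetramethyl-3,4,4a,5,6,7,8,8a-octahydronaphthalene-1-carboxylate (trans ring fusion)
Conditions: H2 (1 atm), Pd/C, EtOAc, rt
Reagents that add atoms: none
Why: Heterogeneous hydrogenation should reduce only the trisubstituted C5=C6 alkene (the tetrasubstituted, ester-conjugated C8=C9 alkene is inert) and deliver hydrogen to the face opposite the axial C10 and C4 methyl groups, which sets C5–H trans to the C10 methyl.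

**Step 9**
Reactants: 14 silyl ether
Product: 15 methyl (4aS,6R,8aR)-6-hydroxy-2,5,5,8a-tetramethyl-3,4,4a,5,6,7,8,8a-octahydronaphthalene-1-carboxylate
Conditions: Bu4NF, THF, 50 °C
Reagents that add atoms: none
Why: Fluoride-mediated desilylation should free the equatorial C3 alcohol while the hindered conjugated ester is untouched.

**Step 10**
Reactants: 15 equatorial alcohol
Product: 16 methyl (4aS,8aR)-2,5,5,8a-tetramethyl-6-oxo-3,4,4a,5,6,7,8,8a-octahydronaphthalene-1-carboxylate
Conditions: Dess–Martin periodinane, CH2Cl2, rt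
Reagents that add atoms: none
Why: Dess–Martin oxidation of the secondary alcohol should give the C3 ketone under neutral conditions, with C5 and C10 not epimerisable.

**Step 11**
Reactants: 16 ketone
Product: 17 methyl (4aS,6S,8aR)-6-hydroxy-2,5,5,8a-tetramethyl-3,4,4a,5,6,7,8,8a-octahydronaphthalene-1-carboxylate (axial C3 alcohol, trans to the C10 methyl)
Conditions: KBH(s-Bu)3 (K-Selectride), THF, −78 °C
Reagents that add atoms: none
Why: The bulky trialkylborohydride should attack the 4,4-dimethyl-3-ketone along the equatorial trajectory, as in triterpenoid 3-ketones, to give the axial alcohol, and it does not reduce the hindered tetrasubstituted enoate at −78 °C.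

**Step 12**
Reactants: 17 axial alcohol
Product: 18 methyl (4aS,6R,8aR)-6-bromo-2,5,5,8a-tetramethyl-3,4,4a,5,6,7,8,8a-octahydronaphthalene-1-carboxylate (equatorial bromide, cis to the C10 methyl)
Conditions: PPh3, CBr4, toluene, 0 to 60 °C
Reagents that add atoms: carbon tetrabromide BrC(Br)(Br)Br
Why: In the Appel reaction bromide should displace the axial oxyphosphonium group from the equatorial direction with inversion, giving the equatorial C3 bromide, which has no antiperiplanar hydrogen and is therefore stable to later bases.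

**Step 13**
Reactants: 18 bromo ester
Product: 19 [(4aS,6R,8aR)-6-bromo-2,5,5,8a-tetramethyl-3,4,4a,5,6,7,8,8a-octahydronaphthalen-1-yl]methanol
Conditions: i-Bu2AlH, CH2Cl2, −78 to 0 °C; aq. KNaC4H4O6 work-up
Reagents that add atoms: none
Why: The electrophilic aluminium hydride should reduce the conjugated ester 1,2 to the C11 allylic alcohol and does not reduce alkyl bromides.

**Step 14**
Reactants: 19 allylic alcohol
Product: 21 (4aS,6R,8aR)-6-bromo-2,5,5,8a-tetramethyl-1-[(phenylsulfonyl)methyl]-3,4,4a,5,6,7,8,8a-octahydronaphthalene, via allylic bromide 20 (not isolated)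
Conditions: PBr3, Et2O, 0 °C; then PhSO2Na, DMF, rt
Reagents that add atoms: sodium benzenesulfinate [Na+].[O-]S(=O)c1ccccc1
Why: The primary allylic alcohol should be brominated and the labile bromide S-alkylates the sulfinate by SN2 at the unhindered C11, while the secondary, neopentyl-type C3 bromide does not react with this soft nucleophile.

**Step 15**
Reactants: 22 2-methylprop-2-en-1-ol
Product: 23 (S)-(2-methyloxiran-2-yl)methanol
Conditions: Ti(OiPr)4 (cat.), L-(+)-diisopropyl tartrate (cat.), t-BuOOH, 4 Å molecular sieves, CH2Cl2, −20 °C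
Reagents that add atoms: tert-butyl hydroperoxide CC(C)(C)OO
Why: Sharpless asymmetric epoxidation with the L-(+)-tartrate should deliver oxygen to the face of the allylic alcohol that gives the (S)-epoxy alcohol, as it does for other 2-substituted allylic alcohols.

**Step 16**
Reactants: 23 (S)-2-methylglycidol
Product: 25 (S)-2-methyl-2-vinyloxirane, via epoxy aldehyde 24 (not isolated)
Conditions: Dess–Martin periodinane, CH2Cl2, 0 °C to rt; filtered solution added to Ph3P=CH2 (from Ph3PCH3Br, KOtBu), THF, 0 °C; product distilled with THF and used as a solution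
Reagents that add atoms: methyltriphenylphosphonium bromide C[P+](c1ccccc1)(c1ccccc1)c1ccccc1.[Br-]
Why: Oxidation to the aldehyde and Wittig methylenation should turn the hydroxymethyl group into the vinyl group without touching the quaternary stereocentre, which cannot epimerise.

**Step 17**
Reactants: 21 sulfone; 25 (S)-2-methyl-2-vinyloxirane
Product: 27 (3R)-5-[(4aS,6R,8aR)-6-bromo-2,5,5,8a-tetramethyl-3,4,4a,5,6,7,8,8a-octahydronaphthalen-1-yl]-3-methyl-5-(phenylsulfonyl)pent-1-en-3-ol (C11 epimers), via lithiated sulfone 26 (not isolated)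
Conditions: n-BuLi, THF, −78 °C; DMPU, then 25, −78 °C to rt
Reagents that add atoms: none
Why: The α-sulfonyl carbanion, which alkylates at C11 and not at the fully substituted C8, should open the epoxide by SN2 at its unsubstituted CH2 (sulfone alkylation with an epoxide), so the C13 carbinol keeps the epoxide configuration and becomes (13R), while the hindered equatorial C3 bromide is not attacked at low temperature.

**Step 18**
Reactants: 27 hydroxy sulfone
Product: 28 (3R)-5-[(4aS,6R,8aR)-6-bromo-2,5,5,8a-tetramethyl-3,4,4a,5,6,7,8,8a-octahydronaphthalen-1-yl]-3-methylpent-1-en-3-ol (target)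
Conditions: PdCl2(dppp) (cat.), LiBHEt3, THF, 0 °C
Reagents that add atoms: none
Why: Zerovalent palladium should ionise the allylic sulfone to a π-allyl complex that takes up hydride at the less hindered terminus C11 (palladium-catalysed hydride desulfonylation of allylic sulfones), which keeps the tetrasubstituted C8=C9 alkene; the C3 bromide, both cyclohexyl and neopentyl-type, should resist SN2 hydride and palladium insertion at 0 °C.

**Compound list**
1 | (R)-(−)-carvone | CC1=CC[C@H](CC1=O)C(C)=C | starting material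
2 | (5R)-2,6-dimethyl-5-(prop-1-en-2-yl)cyclohex-2-en-1-one (6-methylcarvone, C6 epimers) | CC1=CC[C@H](C(C)C1=O)C(C)=C | intermediate
3 | (5S)-2,6,6-trimethyl-5-(prop-1-en-2-yl)cyclohex-2-en-1-one | CC1=CC[C@H](C(C)(C)C1=O)C(C)=C | intermediate
4 | (5R)-5-(1-hydroperoxy-1-methoxyethyl)-2,6,6-trimethylcyclohex-2-en-1-one (epimers at the peroxy carbon) | CC1=CC[C@H](C(C)(C)C1=O)C(C)(OC)OO | intermediate
5 | (1R)-2,2,4-trimethyl-3-oxocyclohex-4-en-1-yl acetate | CC1=CC[C@@H](OC(C)=O)C(C)(C)C1=O | intermediate
6 | (5R)-5-hydroxy-2,6,6-trimethylcyclohex-2-en-1-one | CC1=CC[C@@H](O)C(C)(C)C1=O | intermediate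
7 | (5R)-5-(tert-butyldimethylsilyloxy)-2,6,6-trimethylcyclohex-2-en-1-one | CC1=CC[C@@H](O[Si](C)(C)C(C)(C)C)C(C)(C)C1=O | intermediate
8 | lithium (5R)-5-(tert-butyldimethylsilyloxy)-2,6,6-trimethylcyclohex-1-en-1-olate | [Li]OC1=C(C)CC[C@@H](O[Si](C)(C)C(C)(C)C)C1(C)C | intermediate
9 | (5R)-5-(tert-butyldimethylsilyloxy)-2,6,6-trimethylcyclohex-1-en-1-yl trifluoromethanesulfonate | CC1=C(OS(=O)(=O)C(F)(F)F)C(C)(C)[C@H](O[Si](C)(C)C(C)(C)C)CC1 | intermediate
10 | tributyl(vinyl)stannane | C=C[Sn](CCCC)(CCCC)CCCC | starting material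
11 | (4R)-4-(tert-butyldimethylsilyloxy)-1,3,3-trimethyl-2-vinylcyclohex-1-ene | C=CC1=C(C)CC[C@@H](O[Si](C)(C)C(C)(C)C)C1(C)C | intermediate
12 | methyl but-2-ynoate | CC#CC(=O)OC | starting material
13 | methyl (6R,8aR)-6-(tert-butyldimethylsilyloxy)-2,5,5,8a-tetramethyl-3,5,6,7,8,8a-hexahydronaphthalene-1-carboxylate | COC(=O)C1=C(C)CC=C2C(C)(C)[C@H](O[Si](C)(C)C(C)(C)C)CC[C@@]12C | intermediate
14 | methyl (4aS,6R,8aR)-6-(tert-butyldimethylsilyloxy)-2,5,5,8a-tetramethyl-3,4,4a,5,6,7,8,8a-octahydronaphthalene-1-carboxylate | COC(=O)C1=C(C)CC[C@@H]2C(C)(C)[C@H](O[Si](C)(C)C(C)(C)C)CC[C@@]12C | intermediate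
15 | methyl (4aS,6R,8aR)-6-hydroxy-2,5,5,8a-tetramethyl-3,4,4a,5,6,7,8,8a-octahydronaphthalene-1-carboxylate | COC(=O)C1=C(C)CC[C@@H]2C(C)(C)[C@H](O)CC[C@@]12C | intermediate
16 | methyl (4aS,8aR)-2,5,5,8a-tetramethyl-6-oxo-3,4,4a,5,6,7,8,8a-octahydronaphthalene-1-carboxylate | COC(=O)C1=C(C)CC[C@@H]2C(C)(C)C(=O)CC[C@@]12C | intermediate
17 | methyl (4aS,6S,8aR)-6-hydroxy-2,5,5,8a-tetramethyl-3,4,4a,5,6,7,8,8a-octahydronaphthalene-1-carboxylate | COC(=O)C1=C(C)CC[C@@H]2C(C)(C)[C@@H](O)CC[C@@]12C | intermediate
18 | methyl (4aS,6R,8aR)-6-bromo-2,5,5,8a-tetramethyl-3,4,4a,5,6,7,8,8a-octahydronaphthalene-1-carboxylate | COC(=O)C1=C(C)CC[C@@H]2C(C)(C)[C@H](Br)CC[C@@]12C | intermediate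
19 | [(4aS,6R,8aR)-6-bromo-2,5,5,8a-tetramethyl-3,4,4a,5,6,7,8,8a-octahydronaphthalen-1-yl]methanol | OCC1=C(C)CC[C@@H]2C(C)(C)[C@H](Br)CC[C@@]12C | intermediate
20 | (4aS,6R,8aR)-6-bromo-1-(bromomethyl)-2,5,5,8a-tetramethyl-3,4,4a,5,6,7,8,8a-octahydronaphthalene | BrCC1=C(C)CC[C@@H]2C(C)(C)[C@H](Br)CC[C@@]12C | intermediate
21 | (4aS,6R,8aR)-6-bromo-2,5,5,8a-tetramethyl-1-[(phenylsulfonyl)methyl]-3,4,4a,5,6,7,8,8a-octahydronaphthalene | O=S(=O)(CC1=C(C)CC[C@@H]2C(C)(C)[C@H](Br)CC[C@@]12C)c1ccccc1 | intermediate
22 | 2-methylprop-2-en-1-ol | C=C(C)CO | starting material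
23 | (S)-(2-methyloxiran-2-yl)methanol | OC[C@@]1(C)CO1 | intermediate
24 | (R)-2-methyloxirane-2-carbaldehyde | O=C[C@@]1(C)CO1 | intermediate
25 | (S)-2-methyl-2-vinyloxirane | C=C[C@@]1(C)CO1 | intermediate
26 | C11-lithiated sulfone 21 | [Li]C(C1=C(C)CC[C@@H]2C(C)(C)[C@H](Br)CC[C@@]12C)S(=O)(=O)c1ccccc1 | intermediate
27 | (3R)-5-[(4aS,6R,8aR)-6-bromo-2,5,5,8a-tetramethyl-3,4,4a,5,6,7,8,8a-octahydronaphthalen-1-yl]-3-methyl-5-(phenylsulfonyl)pent-1-en-3-ol (C11 epimers) | C=C[C@](C)(O)CC(C1=C(C)CC[C@@H]2C(C)(C)[C@H](Br)CC[C@@]12C)S(=O)(=O)c1ccccc1 | intermediate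
28 | (3R)-5-[(4aS,6R,8aR)-6-bromo-2,5,5,8a-tetramethyl-3,4,4a,5,6,7,8,8a-octahydronaphthalen-1-yl]-3-methylpent-1-en-3-ol | C=C[C@](C)(O)CCC1=C(C)CC[C@@H]2C(C)(C)[C@H](Br)CC[C@@]12C | target

**Step count and risks**
Total step count: 18. Longest linear sequence: 16 steps from (R)-carvone (steps 1–14, 17 and 18); the epoxide branch is steps 15 and 16.

Steps most likely to fail:

Step 7. Bond formation at the fully substituted C10 terminus may be too slow, so that Lewis-acid-induced oligomerisation of the diene, stepwise [2+2] or ene pathways, or erosion of the facial preference overtake the cycloaddition. Fallback: diene 11 is combined instead with the far more electrophilic but-2-ynal (BF3·OEt2, CH2Cl2, −78 °C), which should add with the same orientation to give (6R,8aR)-6-(tert-butyldimethylsilyloxy)-2,5,5,8a-tetramethyl-3,5,6,7,8,8a-hexahydronaphthalene-1-carbaldehyde F1. Pinnick oxidation (NaClO2, NaH2PO4, 2-methylbut-2-ene, t-BuOH/H2O) gives (6R,8aR)-6-(tert-butyldimethylsilyloxy)-2,5,5,8a-tetramethyl-3,5,6,7,8,8a-hexahydronaphthalene-1-carboxylic acid F2, and methylation with trimethylsilyldiazomethane (toluene/MeOH) returns to ester 13.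

Step 12. Displacement of the oxyphosphonium group at the neopentyl-type C3 may stall, so that E2 loss toward a C2=C3 alkene or a Wagner–Meerwein shift of a C4 methyl group takes over. Fallback: axial alcohol 17 is converted with Tf2O/pyridine (CH2Cl2, −20 °C) into methyl (4aS,6S,8aR)-2,5,5,8a-tetramethyl-6-(trifluoromethylsulfonyloxy)-3,4,4a,5,6,7,8,8a-octahydronaphthalene-1-carboxylate F3. The sulfonate is then displaced by Bu4NBr in toluene (0 °C to rt), a non-ionising medium that favours direct SN2 inversion, to give bromide 18.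

Step 17. The hindered carbanion may open the vinyl epoxide at the vinyl terminus (SN2′ course) or react too slowly, and the volatile epoxide is hard to dose. Fallback: it sets out from (S)-2-methylglycidol 23 and sulfone 21 and returns at target 28.
- Compound 23 is silylated (TBSCl, imidazole, DMF) to (R)-tert-butyldimethyl[(2-methyloxiran-2-yl)methoxy]silane F4.
- Lithiated sulfone 26 (from 21, n-BuLi, THF, −78 °C) opens F4 at its CH2 in the presence of BF3·OEt2 to give (2R)-4-[(4aS,6R,8aR)-6-bromo-2,5,5,8a-tetramethyl-3,4,4a,5,6,7,8,8a-octahydronaphthalen-1-yl]-1-(tert-butyldimethylsilyloxy)-2-methyl-4-(phenylsulfonyl)butan-2-ol F5.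
- Desulfonylation as in step 18 (PdCl2(dppp), LiBHEt3, THF, 0 °C) gives (2R)-4-[(4aS,6R,8aR)-6-bromo-2,5,5,8a-tetramethyl-3,4,4a,5,6,7,8,8a-octahydronaphthalen-1-yl]-1-(tert-butyldimethylsilyloxy)-2-methylbutan-2-ol F6.
- Bu4NF (THF) frees (2R)-4-[(4aS,6R,8aR)-6-bromo-2,5,5,8a-tetramethyl-3,4,4a,5,6,7,8,8a-octahydronaphthalen-1-yl]-2-methylbutane-1,2-diol F7.
- Selective oxidation of the primary alcohol (TEMPO cat., PhI(OAc)2, CH2Cl2) gives (2R)-4-[(4aS,6R,8aR)-6-bromo-2,5,5,8a-tetramethyl-3,4,4a,5,6,7,8,8a-octahydronaphthalen-1-yl]-2-hydroxy-2-methylbutanal F8.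
- Wittig methylenation with excess Ph3P=CH2 (THF, 0 °C) gives target 28; here the allylic tertiary alcohol is made only after all substitution chemistry is finished.

**Further compounds**
F1 | step 7 | (6R,8aR)-6-(tert-butyldimethylsilyloxy)-2,5,5,8a-tetramethyl-3,5,6,7,8,8a-hexahydronaphthalene-1-carbaldehyde | O=CC1=C(C)CC=C2C(C)(C)[C@H](O[Si](C)(C)C(C)(C)C)CC[C@@]12C
F2 | step 7 | (6R,8aR)-6-(tert-butyldimethylsilyloxy)-2,5,5,8a-tetramethyl-3,5,6,7,8,8a-hexahydronaphthalene-1-carboxylic acid | OC(=O)C1=C(C)CC=C2C(C)(C)[C@H](O[Si](C)(C)C(C)(C)C)CC[C@@]12C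
F3 | step 12 | methyl (4aS,6S,8aR)-2,5,5,8a-tetramethyl-6-(trifluoromethylsulfonyloxy)-3,4,4a,5,6,7,8,8a-octahydronaphthalene-1-carboxylate | COC(=O)C1=C(C)CC[C@@H]2C(C)(C)[C@@H](OS(=O)(=O)C(F)(F)F)CC[C@@]12C
F4 | step 17 | (R)-tert-butyldimethyl[(2-methyloxiran-2-yl)methoxy]silane | CC(C)(C)[Si](C)(C)OC[C@@]1(C)CO1
F5 | step 17 | (2R)-4-[(4aS,6R,8aR)-6-bromo-2,5,5,8a-tetramethyl-3,4,4a,5,6,7,8,8a-octahydronaphthalen-1-yl]-1-(tert-butyldimethylsilyloxy)-2-methyl-4-(phenylsulfonyl)butan-2-ol | CC(C)(C)[Si](C)(C)OC[C@](C)(O)CC(C1=C(C)CC[C@@H]2C(C)(C)[C@H](Br)CC[C@@]12C)S(=O)(=O)c1ccccc1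
F6 | step 17 | (2R)-4-[(4aS,6R,8aR)-6-bromo-2,5,5,8a-tetramethyl-3,4,4a,5,6,7,8,8a-octahydronaphthalen-1-yl]-1-(tert-butyldimethylsilyloxy)-2-methylbutan-2-ol | CC(C)(C)[Si](C)(C)OC[C@](C)(O)CCC1=C(C)CC[C@@H]2C(C)(C)[C@H](Br)CC[C@@]12C
F7 | step 17 | (2R)-4-[(4aS,6R,8aR)-6-bromo-2,5,5,8a-tetramethyl-3,4,4a,5,6,7,8,8a-octahydronaphthalen-1-yl]-2-methylbutane-1,2-diol | OC[C@](C)(O)CCC1=C(C)CC[C@@H]2C(C)(C)[C@H](Br)CC[C@@]12C
F8 | step 17 | (2R)-4-[(4aS,6R,8aR)-6-bromo-2,5,5,8a-tetramethyl-3,4,4a,5,6,7,8,8a-octahydronaphthalen-1-yl]-2-hydroxy-2-methylbutanal | O=C[C@](C)(O)CCC1=C(C)CC[C@@H]2C(C)(C)[C@H](Br)CC[C@@]12C
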